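**Retrosynthetic overview**
1. The C4–C5 epoxide comes last, by peracid attack on the outer face of the 4,5-E-alkene of the finished ten-membered lactone. Just before that, the C9 acetate and the C8 methacrylate are put stepwise on the 8,9-diol.
2. The ten-membered carbocycle and the γ-lactone form in one flask. The C6–C7 bond is made by a blue-light-driven, CrCl2-catalysed intramolecular allylation of the C6 enal by a 2-(bromomethyl)enoate, followed by lactonisation. Ring order: carbocycle, lactone, epoxide.
3. The bromo-enoate (C11–C13) comes from the C7 aldehyde and methyl acrylate by a Morita–Baylis–Hillman reaction and SN2' bromination.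
4. The C9–C10 bond is made by photochemical decarboxylative vinylation ([Ir(dF(CF3)ppy)2(dtbbpy)]PF6 / NiCl2(dme)). The partners are the half-ester of L-tartrate acetonide (C7–C9, the only source of chirality) and a (Z)-2-iodoenoate.
5. The iodoenoate (C1–C6, C10, C14, C15) comes from geranyl acetate by ozonolysis and iodo-Wittig olefination.

Assumption: the germacrane numbering (C1–C15) of the target is used for every intermediate. CIP letters at C6–C8 change along the route only where substituent ranks change, and the spatial arrangement is always that of the SMILES strings.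

**Step 1**
Reactants: 1 geranyl acetate
Product: 3 (4E)-6-acetoxy-4-methylhex-4-enal, via ozonide 2 (not isolated)
Conditions: O3 (1.0 equiv), CH2Cl2, −78 °C; Me2S, −78 °C to rt
Reagents that add atoms: ozone, [O-][O+]=O
Why: Chemoselective Criegee ozonolysis with reductive work-up, in which the electron-rich isopropylidene alkene reacts much faster than the 2,3-alkene deactivated by the allylic acetate, so the E geometry stays and no stereocentre is made.

**Step 2**
Reactants: 3 (4E)-6-acetoxy-4-methylhex-4-enal; 4 methyl (triphenylphosphoranylidene)acetate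
Product: 6 methyl (2Z,6E)-8-acetoxy-2-iodo-6-methylocta-2,6-dienoate, via iodo ylide 5 (not isolated)
Conditions: 4, NIS, CH2Cl2, −20 °C, 30 min; then 3, −20 °C to rt
Reagents that add atoms: N-iodosuccinimide, O=C1CCC(=O)N1I
Why: Iodination of the stabilised ylide followed by Wittig olefination places the aldehyde chain trans to the ester, as with all ester-stabilised ylides, which gives the (Z)-iodide needed for the ring-cis C1=C10 alkene (the minor E isomer is removed by chromatography).

**Step 3**
Reactants: 7 dimethyl (4R,5R)-2,2-dimethyl-1,3-dioxolane-4,5-dicarboxylate (dimethyl 2,3-O-isopropylidene-L-tartrate)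
Product: 8 (4R,5R)-5-(methoxycarbonyl)-2,2-dimethyl-1,3-dioxolane-4-carboxylic acid
Conditions: KOH (1.0 equiv), MeOH, 0 °C to rt; 1 M HCl
Reagents that add atoms: potassium hydroxide, [K+].[OH-]
Why: Mono-saponification of a C2-symmetric diester, where the first-formed carboxylate slows the second hydrolysis, leaves both bought stereocentres intact because the trans-dioxolane is also the thermodynamic isomer.

**Step 4**
Reactants: 6 methyl (2Z,6E)-8-acetoxy-2-iodo-6-methylocta-2,6-dienoate; 8 (4R,5R)-5-(methoxycarbonyl)-2,2-dimethyl-1,3-dioxolane-4-carboxylic acid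
Product: 9 methyl (4R,5S)-5-[(2E,6E)-8-acetoxy-1-methoxy-6-methyl-1-oxoocta-2,6-dien-2-yl]-2,2-dimethyl-1,3-dioxolane-4-carboxylate
Conditions: 8 (1.3 equiv), Cs2CO3 (1.3 equiv), [Ir(dF(CF3)ppy)2(dtbbpy)]PF6 (1 mol %), NiCl2(dme) (5 mol %), dtbbpy (5 mol %), DMF, 450 nm LEDs, 25 °C
Reagents that add atoms: none
Why: In this metallaphotoredox decarboxylative vinylation, excited [Ir(dF(CF3)ppy)2(dtbbpy)]PF6 oxidises the caesium carboxylate, loss of CO2 gives the dioxolan-4-yl radical at C9, the alkenylnickel species made from 6 and zerovalent nickel traps it, and reductive elimination forms C9–C10 with retained alkene geometry on the ring face anti to the C8 ester, so the bought C8 centre re-sets C9 as the trans (9S) isomer.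

**Step 5**
Reactants: 9 methyl (4R,5S)-5-[(2E,6E)-8-acetoxy-1-methoxy-6-methyl-1-oxoocta-2,6-dien-2-yl]-2,2-dimethyl-1,3-dioxolane-4-carboxylate
Product: 11 methyl (2E,6E)-8-hydroxy-2-[(4S,5S)-5-(hydroxymethyl)-2,2-dimethyl-1,3-dioxolan-4-yl]-6-methylocta-2,6-dienoate, via hydroxy acetate 10 (not isolated)
Conditions: NaBH4, MeOH, 0 °C; then K2CO3 (0.2 equiv), rt
Reagents that add atoms: none
Why: Chemoselective borohydride reduction (only the α-alkoxy ester is activated enough for NaBH4, and the α-branched enoate is inert) is followed in the same flask by Zemplén-type transesterification of the allylic acetate, and no stereocentre is touched.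

**Step 6**
Reactants: 11 methyl (2E,6E)-8-hydroxy-2-[(4S,5S)-5-(hydroxymethyl)-2,2-dimethyl-1,3-dioxolan-4-yl]-6-methylocta-2,6-dienoate
Product: 12 methyl (2E,6E)-2-[(4S,5R)-5-formyl-2,2-dimethyl-1,3-dioxolan-4-yl]-6-methyl-8-oxoocta-2,6-dienoate
Conditions: TEMPO (0.2 equiv), PhI(OAc)2 (2.3 equiv), CH2Cl2, rt
Reagents that add atoms: none
Why: Oxoammonium (TEMPO/PhI(OAc)2) oxidation takes both primary alcohols to the aldehyde level under neutral, water-free conditions without over-oxidation, alkene isomerisation or loss of the trans-dioxolane.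

**Step 7**
Reactants: 12 methyl (2E,6E)-2-[(4S,5R)-5-formyl-2,2-dimethyl-1,3-dioxolan-4-yl]-6-methyl-8-oxoocta-2,6-dienoate; 13 methyl acrylate
Product: 14 methyl (2E,6E)-2-{(4S,5S)-5-[1-hydroxy-2-(methoxycarbonyl)prop-2-en-1-yl]-2,2-dimethyl-1,3-dioxolan-4-yl}-6-methyl-8-oxoocta-2,6-dienoate (both C7 epimers)
Conditions: 13 (3 equiv), DABCO (1 equiv), 1,4-dioxane/H2O 1:1, rt, 12–24 h
Reagents that add atoms: none
Why: In this Morita–Baylis–Hillman reaction only the activated α-alkoxy aldehyde C7 is attacked by the DABCO–acrylate zwitterion, the β,β-disubstituted C6 enal is inert, and the new C7 carbinol centre (a mixture) is erased in step 8.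

**Step 8**
Reactants: 14 Morita–Baylis–Hillman adduct
Product: 15 methyl (2E,6E)-2-{(4S,5S)-5-[(1Z)-3-bromo-2-(methoxycarbonyl)prop-1-en-1-yl]-2,2-dimethyl-1,3-dioxolan-4-yl}-6-methyl-8-oxoocta-2,6-dienoate
Conditions: NBS, Me2S, CH2Cl2, 0 °C to rt
Reagents that add atoms: N-bromosuccinimide, O=C1CCC(=O)N1Br
Why: Corey–Kim-type activation of the allylic alcohol and SN2' attack of bromide give the conjugated, thermodynamically preferred (Z)-2-(bromomethyl)enoate under neutral conditions that spare the acetonide and the enal.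

**Step 9**
Reactants: 15 allylic bromide enal
Product: 17 methyl (1(10)E,4E,6R,7S,8S,9S)-8,9-(isopropylidenedioxy)-12-oxo-6,12-epoxygermacra-1(10),4,11(13)-trien-14-oate (trans-fused lactone; ring-cis C1=C10), via hydroxy ester 16 (not isolated)
Conditions: CrCl2 (20 mol %), 4CzIPN (3 mol %), Hantzsch ester (1.5 equiv), 2,6-lutidine (1.5 equiv), THF/DMF 4:1, 15 added over 12 h to 2 mM, 450 nm LEDs, 20 °C
Reagents that add atoms: none
Why: Proposed new method: divalent chromium is held at catalytic level and regenerated from trivalent chromium by the photoreduced 4CzIPN radical anion, with the Hantzsch ester as terminal electron and proton source; it abstracts bromine from 15 and traps the 2-(methoxycarbonyl)allyl radical, and the equilibrating allylchromium adds through its γ-carbon C7 to the C6 enal in a chair Zimmerman–Traxler array trans-fused to the nascent ten-membered ring (C5 and C8 both equatorial, hence the anti adduct and the trans-lactone); the rigid trans-dioxolane fixes the C7–C8–C9–C10 torsion and lets the tether reach only the C7 face that avoids both A(1,3) strain and a syn-pentane contact between C6 and C10, which sets C6 and C7 as in the target, and the alkoxide then closes the lactone with loss of methanol; the closest known reaction types are the stoichiometric CrCl2 Nozaki–Hiyama ring closure of germacranolide bromo-aldehydes and the intermolecular dual photoredox/chromium allylation of aldehydes, neither of which has been shown as a light-driven macrocyclisation or with a 2-alkoxycarbonylallyl bromide.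

**Step 10**
Reactants: 17 macrocyclic lactone acetonide
Product: 18 methyl (1(10)E,4E,6R,7R,8S,9S)-8,9-dihydroxy-12-oxo-6,12-epoxygermacra-1(10),4,11(13)-trien-14-oate
Conditions: AcOH/H2O 4:1, 40 °C
Reagents that add atoms: none
Why: Acid-catalysed acetal hydrolysis opens the strained trans-fused dioxolane under conditions mild enough for the allylic lactone, and the electron-poor C1=C10 alkene shuts down transannular cyclisation.

**Step 11**
Reactants: 18 macrocyclic 8,9-diol
Product: 19 methyl (1(10)E,4E,6R,7R,8S,9S)-9-acetoxy-8-hydroxy-12-oxo-6,12-epoxygermacra-1(10),4,11(13)-trien-14-oate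
Conditions: Ac2O (1.05 equiv), DMAP (0.05 equiv), pyridine, CH2Cl2, −20 °C
Reagents that add atoms: acetic anhydride, CC(=O)OC(C)=O
Why: This is a kinetic site-selective acylation, because the allylic C9 hydroxyl lies on the ring periphery next to the flat sp2 carbon C10 and takes the limiting anhydride first, whereas the C8 hydroxyl sits in the pocket between the C7 methine, the exocyclic methylene and the C14 ester.

**Step 12**
Reactants: 19 9-acetate 8-alcohol
Product: 20 methyl (1(10)E,4E,6R,7S,8S,9S)-9-acetoxy-8-(methacryloyloxy)-12-oxo-6,12-epoxygermacra-1(10),4,11(13)-trien-14-oate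
Conditions: methacrylic anhydride (2 equiv), DMAP (0.2 equiv), Et3N, CH2Cl2, 0 °C to rt
Reagents that add atoms: methacrylic anhydride, C=C(C)C(=O)OC(=O)C(C)=C
Why: DMAP-catalysed (Steglich-type) acylation of the remaining hindered C8 hydroxyl with excess anhydride at low temperature outruns acetyl migration and leaves all stereocentres untouched.

**Step 13**
Reactants: 20 4,5-alkene diester
Product: 21 target, methyl (1(10)E,4R,5R,6S,7R,8S,9S)-9-acetoxy-4,5-epoxy-8-(methacryloyloxy)-12-oxo-6,12-epoxygermacra-1(10),11(13)-dien-14-oate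
Conditions: mCPBA (1.2 equiv), CH2Cl2, 0 °C
Reagents that add atoms: 3-chloroperbenzoic acid, O=C(OO)c1cccc(Cl)c1
Why: In this Prilezhaev epoxidation only the C4=C5 alkene is electron-rich, and in the A(1,3)-minimised conformer (H6 eclipsing C4=C5) ring carbon C7 covers the inner face, so the peracid attacks the outer face syn to the lactone oxygen and the E-alkene gives the trans (4R,5R)-epoxide.

**Compound list**
1 | geranyl acetate | CC(C)=CCC/C(C)=C/COC(C)=O | starting material
2 | secondary ozonide of the 6,7-alkene of 1 | CC(=O)OC/C=C(\C)CCC1OOC(C)(C)O1 | intermediate (not isolated)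
3 | (4E)-6-acetoxy-4-methylhex-4-enal | O=CCC/C(C)=C/COC(C)=O | intermediate
4 | methyl (triphenylphosphoranylidene)acetate | COC(=O)C=P(c1ccccc1)(c1ccccc1)c1ccccc1 | starting material
5 | methyl iodo(triphenylphosphoranylidene)acetate | COC(=O)C(I)=P(c1ccccc1)(c1ccccc1)c1ccccc1 | intermediate (not isolated)
6 | methyl (2Z,6E)-8-acetoxy-2-iodo-6-methylocta-2,6-dienoate | COC(=O)/C(I)=C/CC/C(C)=C/COC(C)=O | intermediate
7 | dimethyl (4R,5R)-2,2-dimethyl-1,3-dioxolane-4,5-dicarboxylate | COC(=O)[C@@H]1OC(C)(C)O[C@H]1C(=O)OC | starting material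
8 | (4R,5R)-5-(methoxycarbonyl)-2,2-dimethyl-1,3-dioxolane-4-carboxylic acid | COC(=O)[C@@H]1OC(C)(C)O[C@H]1C(=O)O | intermediate
9 | methyl (4R,5S)-5-[(2E,6E)-8-acetoxy-1-methoxy-6-methyl-1-oxoocta-2,6-dien-2-yl]-2,2-dimethyl-1,3-dioxolane-4-carboxylate | COC(=O)[C@@H]1OC(C)(C)O[C@H]1/C(C(=O)OC)=C\CC/C(C)=C/COC(C)=O | intermediate
10 | methyl (2E,6E)-8-acetoxy-2-[(4S,5S)-5-(hydroxymethyl)-2,2-dimethyl-1,3-dioxolan-4-yl]-6-methylocta-2,6-dienoate | OC[C@@H]1OC(C)(C)O[C@H]1/C(C(=O)OC)=C\CC/C(C)=C/COC(C)=O | intermediate (not isolated)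
11 | methyl (2E,6E)-8-hydroxy-2-[(4S,5S)-5-(hydroxymethyl)-2,2-dimethyl-1,3-dioxolan-4-yl]-6-methylocta-2,6-dienoate | OC[C@@H]1OC(C)(C)O[C@H]1/C(C(=O)OC)=C\CC/C(C)=C/CO | intermediate
12 | methyl (2E,6E)-2-[(4S,5R)-5-formyl-2,2-dimethyl-1,3-dioxolan-4-yl]-6-methyl-8-oxoocta-2,6-dienoate | O=C[C@@H]1OC(C)(C)O[C@H]1/C(C(=O)OC)=C\CC/C(C)=C/C=O | intermediate
13 | methyl acrylate | C=CC(=O)OC | starting material
14 | Morita–Baylis–Hillman adduct at C7 (8S,9S; both C7 epimers) | C=C(C(=O)OC)C(O)[C@@H]1OC(C)(C)O[C@H]1/C(C(=O)OC)=C\CC/C(C)=C/C=O | intermediate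
15 | (Z)-2-(bromomethyl)enoate enal (8S,9S) | BrC/C(C(=O)OC)=C\[C@@H]1OC(C)(C)O[C@H]1/C(C(=O)OC)=C\CC/C(C)=C/C=O | intermediate
16 | dimethyl (1(10)E,4E,6R,7S,8S,9S)-6-hydroxy-8,9-(isopropylidenedioxy)germacra-1(10),4,11(13)-triene-12,14-dioate | CC1(C)O[C@H]2[C@@H](C(=C)C(=O)OC)[C@H](O)/C=C(\C)CC/C=C(/C(=O)OC)[C@@H]2O1 | intermediate (not isolated)
17 | macrocyclic trans-lactone 8,9-acetonide (6R,7S,8S,9S) | CC1(C)O[C@H]2[C@H]3C(=C)C(=O)O[C@@H]3/C=C(\C)CC/C=C(/C(=O)OC)[C@@H]2O1 | intermediate
18 | macrocyclic lactone 8,9-diol (6R,7R,8S,9S) | O[C@H]1[C@H]2C(=C)C(=O)O[C@@H]2/C=C(\C)CC/C=C(/C(=O)OC)[C@@H]1O | intermediate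
19 | 9-acetate 8-alcohol (6R,7R,8S,9S) | O[C@H]1[C@H]2C(=C)C(=O)O[C@@H]2/C=C(\C)CC/C=C(/C(=O)OC)[C@@H]1OC(C)=O | intermediate
20 | 8-methacrylate 9-acetate 4,5-alkene (6R,7S,8S,9S) | C=C(C)C(=O)O[C@H]1[C@H]2C(=C)C(=O)O[C@@H]2/C=C(\C)CC/C=C(/C(=O)OC)[C@@H]1OC(C)=O | intermediate
21 | CNP0153978.3 (4R,5R,6S,7R,8S,9S) | C=C(C)C(=O)O[C@H]1[C@H]2C(=C)C(=O)O[C@@H]2[C@H]2O[C@]2(C)CC/C=C(/C(=O)OC)[C@@H]1OC(C)=O | target

**Totals**
Total step count: 13.
Longest linear sequence: 12 steps (1 → 3 → 6 → 9 → 11 → 12 → 14 → 15 → 17 → 18 → 19 → 20 → 21).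

**Three steps most likely to fail**

Step 9 (the proposed new step). Risks:
- At 2 mM the catalytic pool of divalent chromium may trap the allyl radical too slowly, giving reduction or dimers.
- The turnover of the chromium alkoxide may stall.
- The facial selectivity at C7 rests on a conformational argument only.

The fallback sets out from 15 and comes back at 17. Light and catalytic turnover are given up, and the ring is closed by the classical thermal, stoichiometric two-electron Barbier reaction. Slow addition of 15 to excess CrCl2 (8 equiv) in DMF/THF in the dark pre-forms the allylchromium by metal reduction. This is known chemistry for ten-membered germacranolide lactones made from the same kind of bromo-enoate aldehyde. It makes no new compound.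

Step 4. Risks:
- The electron-poor iodide 6 may be reduced directly by the photocatalyst.
- Iodide 6 may act as a Giese acceptor for the C9 radical.
- The tartrate carboxylate, which carries a β-ester, may be hard to oxidise.

The fallback sets out from 8 and 6 and comes back at 9. It inverts the roles of the partners and needs no light. Acid 8 is condensed with N-hydroxyphthalimide (DIC, DMAP cat., CH2Cl2) to the N-hydroxyphthalimide ester F1. Iodide 6 is converted by iodine–magnesium exchange (iPrMgCl·LiCl, THF, −78 °C) into the alkenylmagnesium chloride F2, and then with ZnCl2 into the alkenylzinc chloride F3. The known thermal nickel-catalysed decarboxylative alkenylation of redox-active esters (Ni(acac)2, 2,2'-bipyridine, THF/DMF, rt) joins F1 and F3. The same anti attack on the dioxolanyl radical gives 9.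

Step 11. Risks:
- The two secondary hydroxyls may be acetylated with little discrimination.
- The acetate may migrate before step 12.

The fallback sets out from 18 and comes back at 20. It replaces direct acylation with temporary blocking by a bulkier and therefore more discriminating electrophile. TESCl (1.0 equiv, imidazole, CH2Cl2, −40 °C) gives the 9-O-triethylsilyl ether F4. Methacrylic anhydride/DMAP then gives the 8-O-methacryloyl 9-O-triethylsilyl ether F5. HF·pyridine frees the 8-O-methacryloyl 9-alcohol F6, and Ac2O/DMAP/pyridine gives 20. No free hydroxy acetate occurs on this path, so acetyl migration is excluded.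

**Further compounds**
F1 | step 4 | N-hydroxyphthalimide ester of 8 | COC(=O)[C@@H]1OC(C)(C)O[C@H]1C(=O)ON1C(=O)c2ccccc2C1=O
F2 | step 4 | alkenylmagnesium chloride from 6 | COC(=O)/C([Mg]Cl)=C/CC/C(C)=C/COC(C)=O
F3 | step 4 | alkenylzinc chloride from 6 | COC(=O)/C([Zn]Cl)=C/CC/C(C)=C/COC(C)=O
F0 | step 9 | none | none
F4 | step 11 | 9-O-triethylsilyl ether of 18 | O[C@H]1[C@H]2C(=C)C(=O)O[C@@H]2/C=C(\C)CC/C=C(/C(=O)OC)[C@@H]1O[Si](CC)(CC)CC
F5 | step 11 | 8-O-methacryloyl 9-O-triethylsilyl ether | C=C(C)C(=O)O[C@H]1[C@H]2C(=C)C(=O)O[C@@H]2/C=C(\C)CC/C=C(/C(=O)OC)[C@@H]1O[Si](CC)(CC)CC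
F6 | step 11 | 8-O-methacryloyl 9-alcohol | C=C(C)C(=O)O[C@H]1[C@H]2C(=C)C(=O)O[C@@H]2/C=C(\C)CC/C=C(/C(=O)OC)[C@@H]1O
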